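**Retrosynthetic overview**

1. The target is one resveratrol unit and two oxyresveratrol units (a central one and an outer one); all ring-forming bonds are made on free phenols, as the plant is thought to make them.
2. Last disconnection: C7'–C10 (seven-membered ring), a Friedel–Crafts hydroarylation of the 2,4-dihydroxystilbene of a racemic linear trimer; a chiral Brønsted acid lets this one step pick the enantiomer and the ring that closes.
3. Before that: C8–C10' and C7–O (dihydrofuran of the resveratrol unit), oxidative [3+2] coupling of resveratrol onto an oxyresveratrol dimer.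
4. First: C8''–C14' and C7''–O (dihydrofuran of the outer unit), oxidative dimerisation of oxyresveratrol.
5. Ring order forward: outer dihydrofuran (1 + 1 → 3 via 2), resveratrol-derived dihydrofuran (3 + 4 → 6 via 5), seven-membered ring (6 → 8 via 7).

Locants and ring names:
- Resveratrol unit: C7 (O–CH) carries ring A (4-hydroxyphenyl); C8 carries ring B (3,5-dihydroxyphenyl, C9–C14).
- Central oxyresveratrol unit: C7' carries ring C (2,4-dihydroxyphenyl); C8'; ring D is the central ring (C9'–C14').
- Outer oxyresveratrol unit: C7'' carries ring E (2,4-dihydroxyphenyl); C8'' carries ring G (3,5-dihydroxyphenyl).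
- The target is (7R,8R,7'R,7''S,8''S).

Assumption: the sense of induction of the chiral acid in step 3 cannot be predicted; the (R)-acid is written, and the (S)-acid is used instead if a test run gives the mirror-image series.

**Route**

Step 1
Reactants: 1 oxyresveratrol (two molecules)
Product: 3 racemic trans oxyresveratrol 8''–14' dehydrodimer (2S,3S enantiomer drawn), via para-quinone methide 2 (not isolated)
Conditions: FeCl3·6H2O (1.0 equiv per 1), acetone, 0 °C to rt, dark, N2; pH 7 phosphate/ascorbate quench; C18 chromatography
Reagents that add atoms: none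
Why: Biomimetic oxidative phenol coupling (formal [3+2] of a 4-hydroxystilbene radical with a resorcinol ring, the reaction by which FeCl3·6H2O turns resveratrol into ε-viniferin): the C8'' radical of one molecule bonds to C14' of the second (C8'' set here, racemic), and quinone methide 2 is closed by the neighbouring 13'-OH in a reversible oxa-Michael addition that leaves the two aryl groups trans (C7'').

Step 2
Reactants: 3 racemic oxyresveratrol dehydrodimer; 4 resveratrol (5 equiv)
Product: 6 racemic linear trimer (7R,8R,7''S,8''S enantiomer drawn), via para-quinone methide 5 (not isolated)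
Conditions: FeCl3·6H2O (5 equiv, added over 2 h), acetone, 0 °C; pH 7 quench; preparative C18 HPLC (removes resveratrol dimers, recovered 3 and the 7R*,8R*,7''R*,8''R* diastereomer)
Reagents that add atoms: none
Why: The same oxidative [3+2] coupling run as a cross-coupling, with excess resveratrol as radical donor and the free C10' of ring D (ortho to 11'-OH, para to the ring oxygen) as acceptor; C8 forms without control from the remote outer unit (about 1:1), C7 follows as trans in the oxa-Michael closure of 5, and the wanted relative configuration is secured by the HPLC separation.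

Step 3
Reactants: 6 racemic linear trimer
Product: 8 target (7R,8R,7'R,7''S,8''S), via ortho-quinone methide 7 (not isolated)
Conditions: (R)-3,3'-bis(2,4,6-triisopropylphenyl)-1,1'-binaphthyl-2,2'-diyl N-triflylphosphoramide (10 mol%), MeCN/CH2Cl2 1:1 (2 mM), 5 Å MS, −20 °C to rt; Et3N quench; C18 HPLC
Reagents that add atoms: none
Why: Proposed new method: the chiral acid hydrogen-bonds to the 2-OH of ring C and protonates C8' to give the catalyst-bound ortho-quinone methide 7, in which the two resorcinol rings able to close (ring B and ring G) sit on mirror-related dihydrofurans that differ only in one remote hydroxyl (ring A versus ring E), so the trimer behaves like a meso compound and the face of C7' that the catalyst leaves open decides which ring closes the seven-membered ring; in the (7R,8R,7''S,8''S) enantiomer that face belongs to ring B and gives 7'R with the aryl pseudo-equatorial (H7' anti to H8, the sense expected from the acid closure of ε-viniferin to ampelopsin B), while the mirror-image trimer is closed through ring G to a separable constitutional isomer, so 8 is obtained as one enantiomer in at most 50% yield; closest known reaction types are chiral phosphoric acid-catalysed arene additions to ortho-quinone methides generated from 2-vinylphenols, chiral-acid desymmetrisation of meso substrates and the Brønsted acid cyclisation of ε-viniferin to ampelopsin B.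

**Compound list**

1 | oxyresveratrol, (E)-4-[2-(3,5-dihydroxyphenyl)ethenyl]benzene-1,3-diol | Oc1ccc(/C=C/c2cc(O)cc(O)c2)c(O)c1 | starting material

2 | open para-quinone methide after C8''–C14' coupling, 4-{(2S)-2-(3,5-dihydroxyphenyl)-2-[2-[(E)-2-(2,4-dihydroxyphenyl)ethenyl]-4,6-dihydroxyphenyl]ethylidene}-3-hydroxycyclohexa-2,5-dien-1-one (racemic, ylidene geometry not defined) | Oc1cc(O)c([C@H](c2cc(O)cc(O)c2)C=C2C=CC(=O)C=C2O)c(/C=C/c2ccc(O)cc2O)c1 | intermediate

3 | (2S,3S)-2-(2,4-dihydroxyphenyl)-3-(3,5-dihydroxyphenyl)-4-[(E)-2-(2,4-dihydroxyphenyl)ethenyl]-2,3-dihydro-1-benzofuran-6-ol (racemate; enantiomer drawn leads to 8) | Oc1cc2c(c(/C=C/c3ccc(O)cc3O)c1)[C@H](c1cc(O)cc(O)c1)[C@@H](c1ccc(O)cc1O)O2 | intermediate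

4 | resveratrol, (E)-5-[2-(4-hydroxyphenyl)ethenyl]benzene-1,3-diol | Oc1ccc(/C=C/c2cc(O)cc(O)c2)cc1 | starting material

5 | open para-quinone methide after C8–C10' coupling, 4-[(2R)-2-[(2S,3S)-2-(2,4-dihydroxyphenyl)-3-(3,5-dihydroxyphenyl)-4-[(E)-2-(2,4-dihydroxyphenyl)ethenyl]-6-hydroxy-2,3-dihydro-1-benzofuran-5-yl]-2-(3,5-dihydroxyphenyl)ethylidene]cyclohexa-2,5-dien-1-one (racemic) | O=C1C=CC(=C[C@H](c2cc(O)cc(O)c2)c2c(O)cc3c(c2/C=C/c2ccc(O)cc2O)[C@H](c2cc(O)cc(O)c2)[C@@H](c2ccc(O)cc2O)O3)C=C1 | intermediate

6 | linear trimer, (2R,3R,5S,6S)-6-(2,4-dihydroxyphenyl)-3,5-bis(3,5-dihydroxyphenyl)-4-[(E)-2-(2,4-dihydroxyphenyl)ethenyl]-2-(4-hydroxyphenyl)-2,3,5,6-tetrahydrobenzo[1,2-b:5,4-b']difuran, i.e. 7R,8R,7''S,8''S (racemate; enantiomer drawn leads to 8) | Oc1ccc([C@@H]2Oc3cc4c(c(/C=C/c5ccc(O)cc5O)c3[C@H]2c2cc(O)cc(O)c2)[C@H](c2cc(O)cc(O)c2)[C@@H](c2ccc(O)cc2O)O4)cc1 | intermediate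

7 | ortho-quinone methide of 6: the styryl group of 6 replaced by CH2–CH=(3-hydroxy-6-ylidene-cyclohexa-2,4-dien-1-one), stereocentres as in 6 (ylidene geometry not defined) | Oc1ccc([C@@H]2Oc3cc4c(c(CC=C5C=CC(O)=CC5=O)c3[C@H]2c2cc(O)cc(O)c2)[C@H](c2cc(O)cc(O)c2)[C@@H](c2ccc(O)cc2O)O4)cc1 | intermediate

8 | CNP0283541.1, (7R,8R,7'R,7''S,8''S): trans-dihydrofuran of the resveratrol unit (C7 with 4-hydroxyphenyl, C8) fused to ring D at O11'/C10'; seven-membered ring C8–C9–C10–C7'–C8'–C9'–C10' with 2,4-dihydroxyphenyl on C7' and C8' as CH2; trans-dihydrofuran of the outer unit (C7'' with 2,4-dihydroxyphenyl, C8'' with 3,5-dihydroxyphenyl) fused to ring D at O13'/C14' | Oc1ccc([C@@H]2Oc3cc4c(c5c3[C@H]2c2cc(O)cc(O)c2[C@@H](c2ccc(O)cc2O)C5)[C@H](c2cc(O)cc(O)c2)[C@@H](c2ccc(O)cc2O)O4)cc1 | target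

**Totals**

Total step count: 3. Longest linear sequence: 3 steps (1 → 3 → 6 → 8). Rough expectations: step 1 about 15–20%, step 2 a few per cent of the wanted diastereomer (3 partly recovered), step 3 30–40% against a 50% ceiling.

**Steps most likely to fail, with fallbacks**

Step 2 (most at risk). Resveratrol self-coupling dominates, and 3 can itself act as radical donor through its 2,4-dihydroxystilbene. Ring C, ring E and ring G of 3 and the C12' position of ring D compete as acceptors. There is no diastereocontrol, and the HCl formed may close the seven-membered ring prematurely (2,6-di-tert-butylpyridine is added if that is seen). Fallback: set out from 3 and replace resveratrol by its cheap 3-O-β-D-glucoside, polydatin F1, as the donor (FeCl3·6H2O, acetone/water, 0 °C). The blocked, hindered resorcinol ring of polydatin is a poorer acceptor, so less donor is lost to self-coupling. Every cross-product carries exactly one glucose and is pulled out by polarity. The sugar turns the two enantiomeric series of the trimer monoglucoside F2 into diastereomers that separate on C18. Almond β-glucosidase (pH 5 acetate buffer, 37 °C) then removes the sugar and the route is rejoined at 6, now as the single 7R,8R,7''S,8''S enantiomer, so that step 3 only has to choose the ring.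

Step 3. The catalyst may bind to any of the nine phenols and lose face control. The acid may ionise the C7''–O or C7–O benzylic ether and lead to indane by-products. The ee of 8 cannot exceed the face selectivity of the acid. Fallback: set out from 6 and give up catalyst control. Close the ring with p-TsOH·H2O (5 mol%, MeCN, 0 °C) to racemic 8 plus the isomer closed through ring G, remove that isomer on C18, and resolve the racemate by preparative SFC on an amylose tris(3,5-dimethylphenylcarbamate) phase. The mirror-image component, ent-8 F3, is discarded, and the route is rejoined at 8.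

Step 1. Oxyresveratrol carries two resorcinol-type rings, so 8–8' couplings and couplings onto the 2,4-dihydroxyphenyl ring compete, and acid may close 3 onto ring G. Fallback: reverse the order in which the two dihydrofurans are built. Set out from 1 and 4 and oxidise their mixture (FeCl3·6H2O, acetone, 0 °C, resveratrol in excess), so that the resveratrol donor is put on ring D first. The cross-product, the racemic heterodimer F4 (7R,8R drawn), is taken out of the statistical mixture by C18 HPLC. Then couple it with a second molecule of 1 as donor at C14'/O13' under the same conditions, separate the diastereomers, and rejoin the route at 6.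

**Further compounds**

F1 | step 2 | polydatin, (E)-resveratrol 3-O-β-D-glucopyranoside (purchased) | Oc1ccc(/C=C/c2cc(O)cc(O[C@@H]3O[C@H](CO)[C@@H](O)[C@H](O)[C@H]3O)c2)cc1
F2 | step 2 | mono-β-D-glucopyranoside of 6 on one hydroxyl of ring B, 7R,8R,7''S,8''S | Oc1ccc([C@@H]2Oc3cc4c(c(/C=C/c5ccc(O)cc5O)c3[C@H]2c2cc(O)cc(O[C@@H]3O[C@H](CO)[C@@H](O)[C@H](O)[C@H]3O)c2)[C@H](c2cc(O)cc(O)c2)[C@@H](c2ccc(O)cc2O)O4)cc1
F3 | step 3 | ent-8, (7S,8S,7'S,7''R,8''R) | Oc1ccc([C@H]2Oc3cc4c(c5c3[C@@H]2c2cc(O)cc(O)c2[C@H](c2ccc(O)cc2O)C5)[C@@H](c2cc(O)cc(O)c2)[C@H](c2ccc(O)cc2O)O4)cc1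
F4 | step 1 | (2R,3R)-3-(3,5-dihydroxyphenyl)-4-[(E)-2-(2,4-dihydroxyphenyl)ethenyl]-2-(4-hydroxyphenyl)-2,3-dihydro-1-benzofuran-6-ol (racemate, enantiomer drawn) | Oc1ccc([C@@H]2Oc3cc(O)cc(/C=C/c4ccc(O)cc4O)c3[C@H]2c2cc(O)cc(O)c2)cc1
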